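Ring F is not carried through the synthesis but built last. Its pattern (O–ring E at C1, hydroxyls at C3 and C5, O–ring G at C4, hydrogens at C2 and C6) is exactly what a cyclobutenone/ynol ether benzannulation delivers, so both ether oxygens of ring F are attached beforehand to non-aromatic carbons. One thermal operation joins a 3-benzyloxy-4-aryloxycyclobutenone carrying ring G with the ethynyl ether of the benzylated A–E pentamer, forming the F(C2)–C3 and F(C1)–C6 bonds and closing ring F as a phenol. The pentamer is assembled by copper-catalysed Ullmann etherifications from three small blocks, and a final hydrogenolysis frees all hydroxyls.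

Key step: step 21

Remark: in every ring C1 is the ether carbon nearer ring A; Bn = benzyl, MOM = methoxymethyl; 1,3,5-tris(benzyloxy)benzene and 3,4,5-tris(benzyloxy)benzaldehyde are assumed to be purchasable; the cyclobutenone is used as the racemate because its only stereocentre becomes an aromatic carbon.

**Ring A phenol**

Step 1
Reactants: 1 1,3,5-tris(benzyloxy)benzene
Product: 2 2,4,6-tris(benzyloxy)benzaldehyde
Conditions: POCl3, DMF, 0 °C to 60 °C; then H2O
Reagents that add atoms: N,N-dimethylformamide, CN(C)C=O; water, O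
Why: Vilsmeier–Haack formylation: the three equivalent ring positions are each activated by two ortho and one para alkoxy group, so the chloroiminium ion should attack once and hydrolysis should give a single aldehyde.

Step 2
Reactants: 2 2,4,6-tris(benzyloxy)benzaldehyde
Product: 4 2,4,6-tris(benzyloxy)phenol, via aryl formate 3 (not isolated)
Conditions: mCPBA, CH2Cl2, 0 °C to rt; then K2CO3 (cat.), MeOH, rt, argon
Reagents that add atoms: mCPBA, OOC(=O)c1cccc(Cl)c1
Why: Baeyer–Villiger oxidation in which the electron-rich trialkoxyaryl group migrates in preference to hydride, followed by mild methanolysis of formate 3 that leaves the benzyl ethers untouched.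

**Ring B/D bromophenol**

Step 3
Reactants: 5 4-bromo-2,6-difluorobenzaldehyde; 6 benzyl alcohol (2.2 equiv)
Product: 7 2,6-bis(benzyloxy)-4-bromobenzaldehyde
Conditions: NaH, DMF, 0 °C to rt
Reagents that add atoms: none
Why: Twofold nucleophilic aromatic substitution (SNAr): both fluorides are ortho to the formyl group and far better leaving groups than the para bromide, which should therefore be retained.

Step 4
Reactants: 7 2,6-bis(benzyloxy)-4-bromobenzaldehyde
Product: 9 2,6-bis(benzyloxy)-4-bromophenol, via aryl formate 8 (not isolated)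
Conditions: mCPBA, CH2Cl2, 0 °C to rt; then K2CO3 (cat.), MeOH, rt
Reagents that add atoms: mCPBA, OOC(=O)c1cccc(Cl)c1
Why: Baeyer–Villiger oxidation with aryl migration favoured by the two ortho alkoxy groups, then methanolysis of formate 8; the aryl bromide is inert to peracid.

**Ring C/E iodide**

Step 5
Reactants: 10 2,3,4-trihydroxybenzaldehyde
Product: 11 2,3,4-tris(benzyloxy)benzaldehyde
Conditions: BnBr (3.5 equiv), K2CO3, DMF, 60 °C
Reagents that add atoms: benzyl bromide, BrCc1ccccc1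
Why: Williamson ether synthesis on all three phenolic hydroxyls, the aldehyde-chelated 2-OH included under forcing carbonate conditions.

Step 6
Reactants: 11 2,3,4-tris(benzyloxy)benzaldehyde
Product: 13 2,3,4-tris(benzyloxy)phenol, via aryl formate 12 (not isolated)
Conditions: mCPBA, CH2Cl2, 0 °C to rt; then K2CO3 (cat.), MeOH, rt
Reagents that add atoms: mCPBA, OOC(=O)c1cccc(Cl)c1
Why: Baeyer–Villiger oxidation in which the ortho- and para-alkoxy-substituted aryl group migrates, then methanolysis of formate 12.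

Step 7
Reactants: 13 2,3,4-tris(benzyloxy)phenol
Product: 14 2,3,4-tris(benzyloxy)-6-iodophenol
Conditions: I2, NaHCO3, THF/H2O, 0 °C, dark, argon
Reagents that add atoms: iodine, II
Why: Electrophilic aromatic iodination of the phenoxide, which directs to its only free ortho position (C6) because the para position carries a benzyloxy group.

Step 8
Reactants: 14 2,3,4-tris(benzyloxy)-6-iodophenol
Product: 15 1,2,3-tris(benzyloxy)-5-iodo-4-(methoxymethoxy)benzene
Conditions: NaH, MOMCl, DMF, 0 °C to rt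
Reagents that add atoms: chloromethyl methyl ether, COCCl
Why: O-Alkylation of the sodium phenoxide with the reactive α-chloro ether (Williamson-type acetal formation) masks the one oxygen that must later be freed selectively.

**Two-ring bromide (used twice, for rings B–C and D–E)**

Step 9
Reactants: 9 2,6-bis(benzyloxy)-4-bromophenol; 15 1,2,3-tris(benzyloxy)-5-iodo-4-(methoxymethoxy)benzene (1.3 equiv)
Product: 16 5-bromo-1,3-bis(benzyloxy)-2-[3,4,5-tris(benzyloxy)-2-(methoxymethoxy)phenoxy]benzene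
Conditions: CuI (cat.), picolinic acid (cat.), K3PO4, DMSO, 90 °C, argon
Reagents that add atoms: none
Why: Ullmann diaryl ether synthesis with the CuI/picolinic acid system suited to hindered partners; the C–I bond should react well before the C–Br bond, which is further deactivated by the para phenoxide, and the ortho MOM oxygen can assist by coordinating copper.

**Assembly of the A–E pentamer**

Step 10
Reactants: 4 2,4,6-tris(benzyloxy)phenol; 16 two-ring bromide
Product: 17 A–C trimer MOM ether (eight benzyl ethers; MOM on the C6 oxygen of ring C)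
Conditions: CuI (cat.), N,N-dimethylglycine hydrochloride (cat.), Cs2CO3, 1,4-dioxane, 105 °C, argon
Reagents that add atoms: none
Why: Ullmann diaryl ether synthesis between an electron-rich 2,6-disubstituted phenoxide and an aryl bromide without ortho substituents, the favourable polarity for a hindered ether oxygen.

Step 11
Reactants: 17 A–C trimer MOM ether
Product: 18 A–C trimer phenol (free OH on C6 of ring C)
Conditions: conc. HCl (cat.), MeOH/THF, 50 °C
Reagents that add atoms: none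
Why: Acid-catalysed acetal cleavage (MOM removal) under conditions to which aryl benzyl ethers and diaryl ethers are inert.

Step 12
Reactants: 18 A–C trimer phenol; 16 two-ring bromide
Product: 19 A–E pentamer MOM ether (thirteen benzyl ethers; MOM on the C6 oxygen of ring E)
Conditions: CuI (cat.), N,N-dimethylglycine hydrochloride (cat.), Cs2CO3, 1,4-dioxane, 105 °C, argon
Reagents that add atoms: none
Why: Second Ullmann diaryl ether synthesis of the same type as step 10, again pairing the hindered phenoxide with the unhindered bromide of 16.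

Step 13
Reactants: 19 A–E pentamer MOM ether
Product: 20 A–E pentamer phenol (free OH on C6 of ring E; thirteen benzyl ethers)
Conditions: conc. HCl (cat.), MeOH/THF, 50 °C
Reagents that add atoms: none
Why: Acid-catalysed MOM acetal cleavage as in step 11 exposes the single hydroxyl on C6 of ring E.

Step 14
Reactants: 20 A–E pentamer phenol; 21 trichloroethylene
Product: 22 A–E pentamer (E)-1,2-dichlorovinyl ether
Conditions: K2CO3, DMF, 70 °C
Reagents that add atoms: none
Why: Base-mediated dichlorovinylation: K2CO3 converts trichloroethylene into dichloroacetylene, to which the phenoxide adds in anti fashion to give the (E)-dichlorovinyl ether, and so small an electrophile should tolerate the two ortho substituents.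

Step 15
Reactants: 22 A–E pentamer (E)-1,2-dichlorovinyl ether
Product: 24 A–E pentamer ethynyl ether (O–C≡CH on C6 of ring E), via lithium acetylide 23 (not isolated)
Conditions: n-BuLi (2.5 equiv), THF, −78 to −40 °C; then MeOH, −78 °C; quick filtration through Et3N-deactivated silica, used at once
Reagents that add atoms: none
Why: Dehydrochlorination followed by chlorine–lithium exchange: n-BuLi removes the vinylic proton, chloride is lost to give the chloroalkynyl ether, a second equivalent exchanges the remaining chlorine, and cold protonation of acetylide 23 gives the terminal ynol ether while benzyl ethers are not attacked at −78 °C.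

**Cyclobutenone carrying ring G**

Step 16
Reactants: 25 3,4,5-tris(benzyloxy)benzaldehyde
Product: 27 3,4,5-tris(benzyloxy)phenol, via aryl formate 26 (not isolated)
Conditions: mCPBA, CH2Cl2, 0 °C to rt; then K2CO3 (cat.), MeOH, rt
Reagents that add atoms: mCPBA, OOC(=O)c1cccc(Cl)c1
Why: Baeyer–Villiger oxidation with migration of the para-alkoxy-substituted aryl group, then methanolysis of formate 26.

Step 17
Reactants: 27 3,4,5-tris(benzyloxy)phenol; 28 bromoacetic acid
Product: 29 2-[3,4,5-tris(benzyloxy)phenoxy]acetic acid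
Conditions: NaH (2.2 equiv), THF, 0 °C to reflux; then aq. HCl
Reagents that add atoms: none
Why: Williamson ether synthesis between the sodium phenoxide and sodium bromoacetate, the carboxylate form keeping the acid out of side reactions.

Step 18
Reactants: 6 benzyl alcohol; 21 trichloroethylene
Product: 30 benzyl (E)-1,2-dichlorovinyl ether
Conditions: KH, THF, 0 °C; then 21, −50 °C to rt
Reagents that add atoms: none
Why: Base-mediated dichlorovinylation of the potassium alkoxide by anti addition to dichloroacetylene formed in situ, giving the (E)-dichlorovinyl ether.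

Step 19
Reactants: 30 benzyl (E)-1,2-dichlorovinyl ether
Product: 32 benzyl ethynyl ether, via lithium benzyloxyacetylide 31 (not isolated)
Conditions: n-BuLi (2.2 equiv), Et2O, −78 to −40 °C; then MeOH, −78 °C; cold aqueous work-up, dried solution kept below 0 °C and used at once
Reagents that add atoms: none
Why: Dehydrochlorination and chlorine–lithium exchange as in step 15, with protonation of acetylide 31 and a cold work-up because benzyl ynol ethers rearrange sigmatropically on warming.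

Step 20
Reactants: 29 2-[3,4,5-tris(benzyloxy)phenoxy]acetic acid; 32 benzyl ethynyl ether (2 equiv)
Product: 35 racemic 3-(benzyloxy)-4-[3,4,5-tris(benzyloxy)phenoxy]cyclobut-2-en-1-one, via acid chloride 33 (not isolated), via aryloxyketene 34 (not isolated)
Conditions: (COCl)2, DMF (cat.), CH2Cl2, 0 °C to rt, evaporate; then 32, Et3N (slow addition), CH2Cl2, 0 °C to rt
Reagents that add atoms: none
Why: Acid chloride formation, dehydrochlorination to aryloxyketene 34 and [2+2] ketene–alkyne cycloaddition, in which the nucleophilic CH terminus of the ynol ether bonds to the ketene carbonyl carbon so that benzyloxy ends at C3 and aryloxy at C4; the C4 stereocentre forms as a racemate, which is immaterial because it becomes aromatic in step 21.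

**Key step and deprotection**

Step 21
Reactants: 35 racemic 3-(benzyloxy)-4-[3,4,5-tris(benzyloxy)phenoxy]cyclobut-2-en-1-one (1.5 equiv); 24 A–E pentamer ethynyl ether
Product: 40 heptamer phenol (free OH on C3 of ring F; seventeen benzyl ethers), via vinylketene 36 (not isolated), via vinylcyclobutenone 37 (not isolated), via dienylketene 38 (not isolated), via cyclohexadienone 39 (not isolated)
Conditions: toluene, 80 °C then 110 °C, argon, sealed vessel; then KOH, MeOH/THF, rt
Reagents that add atoms: none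
Why: Thermal 4π electrocyclic opening of 35, with the C4 aryloxy group rotating outward, should give vinylketene 36, whose ketene C=C bond undergoes [2+2] cycloaddition with ynol ether 24 to give vinylcyclobutenone 37; a second 4π opening to dienylketene 38, 6π electrocyclisation to cyclohexadienone 39 and tautomerisation then deliver phenol 40. This is a Danheiser benzannulation, the closest precedent being the same cascade between cyclobutenones and alkoxy- or siloxyalkynes. Ring F is closed by the 6π electrocyclisation, which re-forms the C3–C4 bond after the cycloaddition has made the F(C2)–C3 and F(C1)–C6 bonds. No stereocentre is created, and the one in racemic 35 becomes aromatic C4. The step needs a single regiochemistry in the ketene–alkyne cycloaddition, and the oxygen lone pair of the aryl ethynyl ether secures it by making the terminal CH carbon nucleophilic towards the ketene carbonyl carbon, which places O–ring E meta to the new hydroxyl and para to O–ring G. The aryl ynol ether has no O-alkyl hydrogen for retro-ene loss and so should survive the temperature needed to open the vinylogous-ester cyclobutenone, and the closing KOH treatment returns any product phenol that was O-acylated by excess ketene.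

Step 22
Reactants: 40 heptamer phenol
Product: 41 CNP0292517.0 (target)
Conditions: H2 (1 atm), Pd/C (palladium on carbon), THF/MeOH, rt; filtration and concentration under argon
Reagents that add atoms: none
Why: Catalytic hydrogenolysis of seventeen benzyl aryl ethers, to which diaryl ether bonds and the arene rings are inert, with exclusion of air protecting the electron-rich polyphenol.

**Compound list**

1 | 1,3,5-tris(benzyloxy)benzene | c1(OCc9ccccc9)cc(OCc9ccccc9)cc(OCc9ccccc9)c1 | starting material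
2 | 2,4,6-tris(benzyloxy)benzaldehyde | O=Cc1c(OCc9ccccc9)cc(OCc9ccccc9)cc1OCc9ccccc9 | intermediate
3 | 2,4,6-tris(benzyloxy)phenyl formate | O=COc1c(OCc9ccccc9)cc(OCc9ccccc9)cc1OCc9ccccc9 | intermediate
4 | 2,4,6-tris(benzyloxy)phenol (ring A) | Oc1c(OCc9ccccc9)cc(OCc9ccccc9)cc1OCc9ccccc9 | intermediate
5 | 4-bromo-2,6-difluorobenzaldehyde | O=Cc1c(F)cc(Br)cc1F | starting material
6 | benzyl alcohol | OCc1ccccc1 | starting material
7 | 2,6-bis(benzyloxy)-4-bromobenzaldehyde | O=Cc1c(OCc9ccccc9)cc(Br)cc1OCc9ccccc9 | intermediate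
8 | 2,6-bis(benzyloxy)-4-bromophenyl formate | O=COc1c(OCc9ccccc9)cc(Br)cc1OCc9ccccc9 | intermediate
9 | 2,6-bis(benzyloxy)-4-bromophenol | Oc1c(OCc9ccccc9)cc(Br)cc1OCc9ccccc9 | intermediate
10 | 2,3,4-trihydroxybenzaldehyde | O=Cc1ccc(O)c(O)c1O | starting material
11 | 2,3,4-tris(benzyloxy)benzaldehyde | O=Cc1ccc(OCc9ccccc9)c(OCc9ccccc9)c1OCc9ccccc9 | intermediate
12 | 2,3,4-tris(benzyloxy)phenyl formate | O=COc1ccc(OCc9ccccc9)c(OCc9ccccc9)c1OCc9ccccc9 | intermediate
13 | 2,3,4-tris(benzyloxy)phenol | Oc1ccc(OCc9ccccc9)c(OCc9ccccc9)c1OCc9ccccc9 | intermediate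
14 | 2,3,4-tris(benzyloxy)-6-iodophenol | Oc1c(I)cc(OCc9ccccc9)c(OCc9ccccc9)c1OCc9ccccc9 | intermediate
15 | 1,2,3-tris(benzyloxy)-5-iodo-4-(methoxymethoxy)benzene | COCOc1c(I)cc(OCc9ccccc9)c(OCc9ccccc9)c1OCc9ccccc9 | intermediate
16 | 5-bromo-1,3-bis(benzyloxy)-2-[3,4,5-tris(benzyloxy)-2-(methoxymethoxy)phenoxy]benzene (two-ring bromide) | Brc1cc(OCc9ccccc9)c(Oc2cc(OCc9ccccc9)c(OCc9ccccc9)c(OCc9ccccc9)c2OCOC)c(OCc9ccccc9)c1 | intermediate
17 | A–C trimer MOM ether: 1,2,3-tris(benzyloxy)-4-(methoxymethoxy)-5-{2,6-bis(benzyloxy)-4-[2,4,6-tris(benzyloxy)phenoxy]phenoxy}benzene | COCOc3c(Oc2c(OCc9ccccc9)cc(Oc1c(OCc9ccccc9)cc(OCc9ccccc9)cc1OCc9ccccc9)cc2OCc9ccccc9)cc(OCc9ccccc9)c(OCc9ccccc9)c3OCc9ccccc9 | intermediate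
18 | A–C trimer phenol: 2,3,4-tris(benzyloxy)-6-{2,6-bis(benzyloxy)-4-[2,4,6-tris(benzyloxy)phenoxy]phenoxy}phenol | Oc3c(Oc2c(OCc9ccccc9)cc(Oc1c(OCc9ccccc9)cc(OCc9ccccc9)cc1OCc9ccccc9)cc2OCc9ccccc9)cc(OCc9ccccc9)c(OCc9ccccc9)c3OCc9ccccc9 | intermediate
19 | A–E pentamer MOM ether (MOM ether of 20 at the C6 oxygen of ring E) | COCOc4c(Oc3c(OCc9ccccc9)cc(Oc2c(Oc1c(OCc9ccccc9)cc(Oc5c(OCc9ccccc9)cc(OCc9ccccc9)cc5OCc9ccccc9)cc1OCc9ccccc9)cc(OCc9ccccc9)c(OCc9ccccc9)c2OCc9ccccc9)cc3OCc9ccccc9)cc(OCc9ccccc9)c(OCc9ccccc9)c4OCc9ccccc9 | intermediate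
20 | A–E pentamer phenol: 2,3,4-tris(benzyloxy)-6-{2,6-bis(benzyloxy)-4-[2,3,4-tris(benzyloxy)-6-{2,6-bis(benzyloxy)-4-[2,4,6-tris(benzyloxy)phenoxy]phenoxy}phenoxy]phenoxy}phenol | Oc4c(Oc3c(OCc9ccccc9)cc(Oc2c(Oc1c(OCc9ccccc9)cc(Oc5c(OCc9ccccc9)cc(OCc9ccccc9)cc5OCc9ccccc9)cc1OCc9ccccc9)cc(OCc9ccccc9)c(OCc9ccccc9)c2OCc9ccccc9)cc3OCc9ccccc9)cc(OCc9ccccc9)c(OCc9ccccc9)c4OCc9ccccc9 | intermediate
21 | trichloroethylene | ClC=C(Cl)Cl | starting material
22 | A–E pentamer (E)-1,2-dichlorovinyl ether (dichlorovinyl on the C6 oxygen of ring E) | Cl/C=C(/Cl)Oc4c(Oc3c(OCc9ccccc9)cc(Oc2c(Oc1c(OCc9ccccc9)cc(Oc5c(OCc9ccccc9)cc(OCc9ccccc9)cc5OCc9ccccc9)cc1OCc9ccccc9)cc(OCc9ccccc9)c(OCc9ccccc9)c2OCc9ccccc9)cc3OCc9ccccc9)cc(OCc9ccccc9)c(OCc9ccccc9)c4OCc9ccccc9 | intermediate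
23 | lithium acetylide of 24 | [Li]C#COc4c(Oc3c(OCc9ccccc9)cc(Oc2c(Oc1c(OCc9ccccc9)cc(Oc5c(OCc9ccccc9)cc(OCc9ccccc9)cc5OCc9ccccc9)cc1OCc9ccccc9)cc(OCc9ccccc9)c(OCc9ccccc9)c2OCc9ccccc9)cc3OCc9ccccc9)cc(OCc9ccccc9)c(OCc9ccccc9)c4OCc9ccccc9 | intermediate
24 | A–E pentamer ethynyl ether (O–C≡CH on C6 of ring E; thirteen benzyl ethers) | C#COc4c(Oc3c(OCc9ccccc9)cc(Oc2c(Oc1c(OCc9ccccc9)cc(Oc5c(OCc9ccccc9)cc(OCc9ccccc9)cc5OCc9ccccc9)cc1OCc9ccccc9)cc(OCc9ccccc9)c(OCc9ccccc9)c2OCc9ccccc9)cc3OCc9ccccc9)cc(OCc9ccccc9)c(OCc9ccccc9)c4OCc9ccccc9 | intermediate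
25 | 3,4,5-tris(benzyloxy)benzaldehyde | O=Cc1cc(OCc9ccccc9)c(OCc9ccccc9)c(OCc9ccccc9)c1 | starting material
26 | 3,4,5-tris(benzyloxy)phenyl formate | O=COc1cc(OCc9ccccc9)c(OCc9ccccc9)c(OCc9ccccc9)c1 | intermediate
27 | 3,4,5-tris(benzyloxy)phenol (ring G) | Oc1cc(OCc9ccccc9)c(OCc9ccccc9)c(OCc9ccccc9)c1 | intermediate
28 | bromoacetic acid | OC(=O)CBr | starting material
29 | 2-[3,4,5-tris(benzyloxy)phenoxy]acetic acid | OC(=O)COc1cc(OCc9ccccc9)c(OCc9ccccc9)c(OCc9ccccc9)c1 | intermediate
30 | benzyl (E)-1,2-dichlorovinyl ether | Cl/C=C(/Cl)OCc1ccccc1 | intermediate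
31 | lithium benzyloxyacetylide | [Li]C#COCc1ccccc1 | intermediate
32 | benzyl ethynyl ether | C#COCc1ccccc1 | intermediate
33 | 2-[3,4,5-tris(benzyloxy)phenoxy]acetyl chloride | ClC(=O)COc1cc(OCc9ccccc9)c(OCc9ccccc9)c(OCc9ccccc9)c1 | intermediate
34 | [3,4,5-tris(benzyloxy)phenoxy]ketene | O=C=COc1cc(OCc9ccccc9)c(OCc9ccccc9)c(OCc9ccccc9)c1 | intermediate
35 | racemic 3-(benzyloxy)-4-[3,4,5-tris(benzyloxy)phenoxy]cyclobut-2-en-1-one | O=C1C=C(OCc9ccccc9)C1Oc2cc(OCc9ccccc9)c(OCc9ccccc9)c(OCc9ccccc9)c2 | intermediate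
36 | (Z)-3-(benzyloxy)-4-[3,4,5-tris(benzyloxy)phenoxy]buta-1,3-dien-1-one (vinylketene) | O=C=C/C(OCc9ccccc9)=C/Oc2cc(OCc9ccccc9)c(OCc9ccccc9)c(OCc9ccccc9)c2 | intermediate
37 | racemic 4-{(Z)-1-(benzyloxy)-2-[3,4,5-tris(benzyloxy)phenoxy]ethenyl}-3-(A–E pentamer-oxy)cyclobut-2-en-1-one | O=C6C=C(Oc4c(Oc3c(OCc9ccccc9)cc(Oc2c(Oc1c(OCc9ccccc9)cc(Oc5c(OCc9ccccc9)cc(OCc9ccccc9)cc5OCc9ccccc9)cc1OCc9ccccc9)cc(OCc9ccccc9)c(OCc9ccccc9)c2OCc9ccccc9)cc3OCc9ccccc9)cc(OCc9ccccc9)c(OCc9ccccc9)c4OCc9ccccc9)C6/C(OCc9ccccc9)=C/Oc7cc(OCc9ccccc9)c(OCc9ccccc9)c(OCc9ccccc9)c7 | intermediate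
38 | (3E,5Z)-5-(benzyloxy)-3-(A–E pentamer-oxy)-6-[3,4,5-tris(benzyloxy)phenoxy]hexa-1,3,5-trien-1-one (dienylketene) | C(/C=C=O)(Oc4c(Oc3c(OCc9ccccc9)cc(Oc2c(Oc1c(OCc9ccccc9)cc(Oc5c(OCc9ccccc9)cc(OCc9ccccc9)cc5OCc9ccccc9)cc1OCc9ccccc9)cc(OCc9ccccc9)c(OCc9ccccc9)c2OCc9ccccc9)cc3OCc9ccccc9)cc(OCc9ccccc9)c(OCc9ccccc9)c4OCc9ccccc9)=C/C(OCc9ccccc9)=C/Oc7cc(OCc9ccccc9)c(OCc9ccccc9)c(OCc9ccccc9)c7 | intermediate
39 | racemic 5-(benzyloxy)-3-(A–E pentamer-oxy)-6-[3,4,5-tris(benzyloxy)phenoxy]cyclohexa-2,4-dien-1-one | O=C6C=C(Oc4c(Oc3c(OCc9ccccc9)cc(Oc2c(Oc1c(OCc9ccccc9)cc(Oc5c(OCc9ccccc9)cc(OCc9ccccc9)cc5OCc9ccccc9)cc1OCc9ccccc9)cc(OCc9ccccc9)c(OCc9ccccc9)c2OCc9ccccc9)cc3OCc9ccccc9)cc(OCc9ccccc9)c(OCc9ccccc9)c4OCc9ccccc9)C=C(OCc9ccccc9)C6Oc7cc(OCc9ccccc9)c(OCc9ccccc9)c(OCc9ccccc9)c7 | intermediate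
40 | heptamer phenol: rings A–G, free OH on C3 of ring F, benzyl ether on every other oxygen (seventeen) | C(c9ccccc9)Oc1cc(OCc9ccccc9)c(Oc2cc(OCc9ccccc9)c(Oc3cc(OCc9ccccc9)c(OCc9ccccc9)c(OCc9ccccc9)c3Oc3cc(OCc9ccccc9)c(Oc4cc(OCc9ccccc9)c(OCc9ccccc9)c(OCc9ccccc9)c4Oc4cc(O)c(Oc5cc(OCc9ccccc9)c(OCc9ccccc9)c(OCc9ccccc9)c5)c(OCc9ccccc9)c4)c(OCc9ccccc9)c3)c(OCc9ccccc9)c2)c(OCc9ccccc9)c1 | intermediate
41 | CNP0292517.0 | Oc1cc(O)c(Oc2cc(O)c(Oc3cc(O)c(O)c(O)c3Oc3cc(O)c(Oc4cc(O)c(O)c(O)c4Oc4cc(O)c(Oc5cc(O)c(O)c(O)c5)c(O)c4)c(O)c3)c(O)c2)c(O)c1 | target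

**Step count and risks**

Total step count: 22. Longest linear sequence: 13 steps (steps 5 to 15, then 21 and 22).

Steps most likely to fail:

1. Step 21. The ring opening of the vinylogous-ester cyclobutenone may be slow, and the vinylketene may dimerise or acylate the product faster than it is captured by the bulky ynol ether, which may itself polymerise on heating. Fallback: from bromophenol 9 and pentamer phenol 20, rings F and G would be attached as a preformed unit by copper chemistry. Benzylation of commercial 5-bromobenzene-1,2,3-triol (BnBr, K2CO3, DMF) gives 5-bromo-1,2,3-tris(benzyloxy)benzene F1. Bromine–lithium exchange (n-BuLi, THF, −78 °C), B(OiPr)3 and aqueous acid give [3,4,5-tris(benzyloxy)phenyl]boronic acid F2. Chan–Lam coupling of 9 with F2 (Cu(OAc)2, pyridine, 4 Å sieves, air, CH2Cl2, rt) leaves the aryl bromide untouched and gives 5-bromo-1,3-bis(benzyloxy)-2-[3,4,5-tris(benzyloxy)phenoxy]benzene F3. Ullmann coupling of 20 with F3 under the conditions of step 12 gives the fully benzylated heptamer (eighteen benzyl ethers) F4, and hydrogenolysis as in step 22 rejoins the route at 41.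

2. Step 9. Carbon–oxygen bond formation between a 2,6-disubstituted phenoxide and an ortho-substituted aryl iodide may stall, and prolonged heating may bring the carbon–bromine bond into play, causing oligomerisation or reduction of the iodide. Fallback: from iodide 15, oxidation to trivalent iodine with mCPBA and TsOH·H2O in the presence of 1,3,5-trimethoxybenzene (MeCN, rt) should give [3,4,5-tris(benzyloxy)-2-(methoxymethoxy)phenyl](2,4,6-trimethoxyphenyl)iodonium tosylate F5. Metal-free O-arylation of 9 with F5 (KOt-Bu, THF, rt) transfers the less electron-rich aryl group, tolerates ortho substituents on both partners, cannot touch the aryl bromide, and rejoins the route at 16.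

3. Step 20 (with step 19). The benzyl ynol ether may rearrange thermally or the ketene may dimerise before the cycloaddition takes place. Fallback: from acid 29, the same ketene generation in the presence of commercial ethoxyacetylene, a thermally robust ynol ether, gives racemic 3-ethoxy-4-[3,4,5-tris(benzyloxy)phenoxy]cyclobut-2-en-1-one F6. Benzannulation with 24 as in step 21 gives the heptamer with an ethyl ether on C5 of ring F, a free C3 hydroxyl and sixteen benzyl ethers F7. Hydrogenolysis as in step 22 gives the ring F mono-ethyl ether of the target F8, and BBr3 (CH2Cl2, −78 °C to rt) cleaves the remaining ethyl ether to rejoin the route at 41.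

Further compounds
F1 | step 21 | 5-bromo-1,2,3-tris(benzyloxy)benzene | Brc1cc(OCc9ccccc9)c(OCc9ccccc9)c(OCc9ccccc9)c1
F2 | step 21 | [3,4,5-tris(benzyloxy)phenyl]boronic acid | OB(O)c1cc(OCc9ccccc9)c(OCc9ccccc9)c(OCc9ccccc9)c1
F3 | step 21 | 5-bromo-1,3-bis(benzyloxy)-2-[3,4,5-tris(benzyloxy)phenoxy]benzene | Brc1cc(OCc9ccccc9)c(Oc2cc(OCc9ccccc9)c(OCc9ccccc9)c(OCc9ccccc9)c2)c(OCc9ccccc9)c1
F4 | step 21 | fully benzylated heptamer (eighteen benzyl ethers) | C(c9ccccc9)Oc1cc(OCc9ccccc9)c(Oc2cc(OCc9ccccc9)c(Oc3cc(OCc9ccccc9)c(OCc9ccccc9)c(OCc9ccccc9)c3Oc3cc(OCc9ccccc9)c(Oc4cc(OCc9ccccc9)c(OCc9ccccc9)c(OCc9ccccc9)c4Oc4cc(OCc9ccccc9)c(Oc5cc(OCc9ccccc9)c(OCc9ccccc9)c(OCc9ccccc9)c5)c(OCc9ccccc9)c4)c(OCc9ccccc9)c3)c(OCc9ccccc9)c2)c(OCc9ccccc9)c1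
F5 | step 9 | [3,4,5-tris(benzyloxy)-2-(methoxymethoxy)phenyl](2,4,6-trimethoxyphenyl)iodonium 4-methylbenzenesulfonate | COCOc1c([I+]c2c(OC)cc(OC)cc2OC)cc(OCc9ccccc9)c(OCc9ccccc9)c1OCc9ccccc9.Cc1ccc(cc1)S(=O)(=O)[O-]
F6 | step 20 | racemic 3-ethoxy-4-[3,4,5-tris(benzyloxy)phenoxy]cyclobut-2-en-1-one | O=C1C=C(OCC)C1Oc2cc(OCc9ccccc9)c(OCc9ccccc9)c(OCc9ccccc9)c2
F7 | step 20 | heptamer with ethyl ether on C5 of ring F, free OH on C3 of ring F and sixteen benzyl ethers | C(c9ccccc9)Oc1cc(OCc9ccccc9)c(Oc2cc(OCc9ccccc9)c(Oc3cc(OCc9ccccc9)c(OCc9ccccc9)c(OCc9ccccc9)c3Oc3cc(OCc9ccccc9)c(Oc4cc(OCc9ccccc9)c(OCc9ccccc9)c(OCc9ccccc9)c4Oc4cc(O)c(Oc5cc(OCc9ccccc9)c(OCc9ccccc9)c(OCc9ccccc9)c5)c(OCC)c4)c(OCc9ccccc9)c3)c(OCc9ccccc9)c2)c(OCc9ccccc9)c1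
F8 | step 20 | target bearing an ethyl ether on the C5 oxygen of ring F | Oc1cc(O)c(Oc2cc(O)c(Oc3cc(O)c(O)c(O)c3Oc3cc(O)c(Oc4cc(O)c(O)c(O)c4Oc4cc(O)c(Oc5cc(O)c(O)c(O)c5)c(OCC)c4)c(O)c3)c(O)c2)c(O)c1
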